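Cuts (flavone numbering): O1–C2 of ring C, then C4a–C5 of ring A, then C2–C3 and C4–C4a of the chain. This leaves triacetic acid lactone, an acetyl donor and a benzodioxane-6-carboxylate (ring B, dioxane ring, syringyl ring). The dioxane is cut at its two alkyl C–O bonds to a 3-arylglycidol and methyl 3-O-methylgallate.
Feature used: C5–C6–C7–C8–C8a–C4a–C4–C3–C2 of rings A and C is a nine-carbon chain with oxygen on every second atom (C5, C7, C8a, C4, C2). It is a folded 9-aryl-3,5,7,9-tetraoxononanoate whose C4a methylene lies six atoms from the carboxyl carbon C5.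
Forward order: dioxane ring (steps 7 and 9), chain attached at C2–C3 (step 11), ring A by Claisen folding of the pyranone-masked chain (step 12), ring C by cyclodehydration together with deprotection (step 13).
Stereochemistry: one Katsuki–Sharpless epoxidation sets both centres as (2S,3S). SN2 inversion at the benzylic carbon (step 7) and at the carbinol carbon (step 9) converts them into the trans-(2R,3R)-dioxane, which no later step touches.

Key step: step 12

Assumption: 1, 7 and 12 are taken as commercial, and β-polycarbonyl compounds are written in their keto forms whatever tautomer prevails.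
Abbreviations: MOM = methoxymethyl; TBS = tert-butyldimethylsilyl; Syr = 3,5-dimethoxy-4-(methoxymethoxy)phenyl; BD = (2R,3R)-2-(TBSO-methyl)-3-Syr-8-methoxy-2,3-dihydro-1,4-benzodioxin-6-yl. In BD, O1 lies next to C8–OMe and is bonded to C2, which bears CH2OTBS; O4 is bonded to C3, which bears Syr.

Step 1
Reactants: 1 syringaldehyde (4-hydroxy-3,5-dimethoxybenzaldehyde)
Product: 2 3,5-dimethoxy-4-(methoxymethoxy)benzaldehyde
Conditions: MOMCl (1.3 equiv), K2CO3, acetone, 0 °C to rt
Reagents that add atoms: chloromethyl methyl ether (MOMCl), COCCl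
Why: Williamson-type O-alkylation of the acidic para-formyl phenoxide by the reactive α-chloro ether installs an acetal that withstands all later basic, reductive and carbanion steps and falls in the final acid treatment.

Step 2
Reactants: 2 3,5-dimethoxy-4-(methoxymethoxy)benzaldehyde
Product: 3 ethyl (E)-3-Syr-prop-2-enoate
Conditions: (EtO)2P(O)CH2CO2Et, NaH, THF, 0 °C to rt
Reagents that add atoms: triethyl phosphonoacetate, CCOC(=O)CP(=O)(OCC)OCC
Why: Horner–Wadsworth–Emmons olefination of an aromatic aldehyde with a stabilised phosphonate anion should give the (E)-cinnamate.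

Step 3
Reactants: 3 ethyl (E)-3-Syr-prop-2-enoate
Product: 4 (E)-3-Syr-prop-2-en-1-ol
Conditions: iBu2AlH (2.2 equiv), CH2Cl2, −78 °C; aq. potassium sodium tartrate
Reagents that add atoms: none
Why: 1,2-reduction of an α,β-unsaturated ester with two equivalents of iBu2AlH at low temperature stops at the allylic alcohol and leaves alkene geometry and acetal untouched.

Step 4
Reactants: 4 (E)-3-Syr-prop-2-en-1-ol
Product: 5 [(2S,3S)-3-Syr-oxiran-2-yl]methanol
Conditions: Ti(OiPr)4 (10 mol %), L-(+)-diisopropyl tartrate (12 mol %), tBuOOH (2 equiv, decane), 4 Å sieves, CH2Cl2, −25 °C; NaOH in brine, 0 °C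
Reagents that add atoms: tert-butyl hydroperoxide, CC(C)(C)OO
Why: Katsuki–Sharpless asymmetric epoxidation of an (E)-cinnamyl alcohol, in which the complex of Ti(OiPr)4 and L-(+)-tartrate delivers oxygen to the alkene face that gives the (2S,3S)-epoxide (both stereocentres are set here, trans through the alkene geometry), while catalytic loading, sieves, low temperature and a basic work-up limit Lewis-acid opening of the benzylic epoxide.

Step 5
Reactants: 5 [(2S,3S)-3-Syr-oxiran-2-yl]methanol
Product: 6 tert-butyl{[(2S,3S)-3-Syr-oxiran-2-yl]methoxy}dimethylsilane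
Conditions: TBSCl, imidazole, CH2Cl2, 0 °C to rt
Reagents that add atoms: tert-butyldimethylsilyl chloride, CC(C)(C)[Si](C)(C)Cl
Why: Imidazole-promoted silylation of a primary alcohol is mild enough for the epoxide, shuts off Payne rearrangement in step 7 and already places the final protecting group on the hydroxymethyl arm.

Step 6
Reactants: 7 methyl 3,4-dihydroxy-5-methoxybenzoate
Product: 8 methyl 3-hydroxy-5-methoxy-4-(prop-2-en-1-yloxy)benzoate
Conditions: allyl bromide (1.05 equiv), NaHCO3 (1.2 equiv), DMF, 40 °C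
Reagents that add atoms: allyl bromide, C=CCBr
Why: Regioselective Williamson etherification, since the weak base ionises only the 4-OH (para to the ester and the more acidic one), a selectivity established for 3,4-dihydroxybenzaldehydes and gallates, so the 3-OH stays free for step 7.

Step 7
Reactants: 6 tert-butyl{[(2S,3S)-3-Syr-oxiran-2-yl]methoxy}dimethylsilane; 8 methyl 3-hydroxy-5-methoxy-4-(prop-2-en-1-yloxy)benzoate
Product: 9 methyl 3-[(1R,2S)-3-(TBSO)-2-hydroxy-1-Syr-propoxy]-5-methoxy-4-(prop-2-en-1-yloxy)benzoate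
Conditions: 8 (1.3 equiv), Cs2CO3 (20 mol %), DMF, 80 °C
Reagents that add atoms: none
Why: Base-catalysed SN2 opening of a 3-arylglycidyl ether by a phenoxide, which attacks the arene-activated benzylic carbon rather than the carbon next to the electron-withdrawing CH2OSi group and does so with inversion (3S becomes 1R), while the other C–O bond and its configuration are kept.

Step 8
Reactants: 9 methyl 3-[(1R,2S)-3-(TBSO)-2-hydroxy-1-Syr-propoxy]-5-methoxy-4-(prop-2-en-1-yloxy)benzoate
Product: 10 methyl 3-[(1R,2S)-3-(TBSO)-2-hydroxy-1-Syr-propoxy]-4-hydroxy-5-methoxybenzoate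
Conditions: Pd(PPh3)4 (5 mol %), morpholine (3 equiv), THF, rt
Reagents that add atoms: none
Why: Tsuji–Trost deallylation, in which zerovalent palladium ionises the aryl allyl ether (a good leaving phenoxide, para to the ester) and morpholine captures the π-allyl unit, leaving silyl ether, acetal, ester and both stereocentres alone.

Step 9
Reactants: 10 methyl 3-[(1R,2S)-3-(TBSO)-2-hydroxy-1-Syr-propoxy]-4-hydroxy-5-methoxybenzoate
Product: 11 methyl (2R,3R)-2-(TBSO-methyl)-3-Syr-8-methoxy-2,3-dihydro-1,4-benzodioxine-6-carboxylate (BD-CO2Me)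
Conditions: PPh3, diisopropyl azodicarboxylate, THF (0.02 M), 0 °C to rt
Reagents that add atoms: none
Why: Intramolecular Mitsunobu etherification (6-exo-tet), in which the acidic phenol displaces the oxyphosphonium group at the non-benzylic carbinol carbon with inversion (S becomes R), so that the erythro precursor closes to the trans-(2R,3R)-benzodioxane.

Step 10
Reactants: 12 triacetic acid lactone (4-hydroxy-6-methyl-2H-pyran-2-one)
Product: 13 tetraacetic acid lactone (4-hydroxy-6-(2-oxopropyl)-2H-pyran-2-one)
Conditions: LiN(iPr)2 (2.2 equiv), THF, −78 to −20 °C; MeC(O)N(OMe)Me, −78 to 0 °C; 1 M HCl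
Reagents that add atoms: N-methoxy-N-methylacetamide, CC(=O)N(C)OC
Why: Claisen-type C-acylation of a dianion at its last-formed and most basic site, the 6-methylene carbon, with a Weinreb amide whose chelated tetrahedral adduct survives until the quench and so prevents over-addition and proton exchange.

Step 11
Reactants: 13 tetraacetic acid lactone; 11 BD-CO2Me
Product: 14 4-hydroxy-6-[4-(BD)-2,4-dioxobutyl]-2H-pyran-2-one
Conditions: 13 (2.2 equiv), LiN(iPr)2 (6.6 equiv), THF, −78 to 0 °C; 11, 0 °C to rt; cold 1 M HCl to pH 3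
Reagents that add atoms: none
Why: Crossed Claisen condensation of a β-polycarbonyl trianion with a non-enolisable aromatic ester, in which the terminal carbanion (formed last, hence most reactive) takes the aroyl group, the surplus trianion absorbs the acidic proton of the new 1,3-diketone, and the ester partner offers no acidic hydrogen at its stereocentres.

Step 12
Reactants: 14 4-hydroxy-6-[4-(BD)-2,4-dioxobutyl]-2H-pyran-2-one
Product: 16 1-(BD)-3-(2,4,6-trihydroxyphenyl)propane-1,3-dione, via tetraketo methyl ester 15 (not isolated)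
Conditions: Mg(OMe)2 (8 equiv), MeOH, reflux; cold 0.5 M HCl to pH 4
Reagents that add atoms: none
Why: Proposed new method: methoxide should add to the magnesium-bound lactone carbonyl of 14 and unzip the pyranone to ester 15, held as a magnesium polyenolate, after which the C4a methylene (between the C8a and C4 carbonyls) attacks the ester carbon C5, methoxide leaves, and tautomerisation to the phloroglucinol makes the new C4a–C5 bond irreversible. The closest known reaction type is the Mg(OMe)2-mediated Claisen (Dieckmann-type) cyclisation of 6-(2-oxoalkyl)-4-hydroxy-2-pyranones and of 3,5,7-triketo esters to acylphloroglucinols, but a chain with a fourth ketone, which opens further folding modes, has not been shown to close this way. Ring A closes in a 6-(enolexo)-exo-trig mode. No stereocentre is formed, and the two dioxane centres bear no acidic hydrogen and remain (2R,3R). The step needs chemoselectivity for acyl substitution at C5 over the aldol closures C6 onto C4, C3 onto C7 and C8 onto C2. Chelation should secure it by holding the ketone carbons as unreactive enolates, so that the ester is the one carbonyl that carries a leaving group, and the aroyl carbon C2 is further deactivated by its trialkoxyarene donor.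

Step 13
Reactants: 16 1-(BD)-3-(2,4,6-trihydroxyphenyl)propane-1,3-dione
Product: 18 palstatin, via deprotected diketone 17 (not isolated)
Conditions: HCl (1.25 M in MeOH), rt to 55 °C
Reagents that add atoms: none
Why: Acid-catalysed cyclodehydration of an o-hydroxyaryl 1,3-diketone (the closing stage of the Baker–Venkataraman flavone synthesis), in which either of the two equivalent ortho phenols adds to the aroyl carbon C2 and water is lost to give the 4-pyranone, while the same acid solvolyses the MOM acetal and the primary silyl ether and any reversible ionisation at the benzylic dioxane carbon would reclose to the favoured trans ring.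

Compound list
1 | syringaldehyde (4-hydroxy-3,5-dimethoxybenzaldehyde) | COc1cc(C=O)cc(OC)c1O | starting material
2 | 3,5-dimethoxy-4-(methoxymethoxy)benzaldehyde | COCOc1c(OC)cc(C=O)cc1OC | intermediate
3 | ethyl (E)-3-[3,5-dimethoxy-4-(methoxymethoxy)phenyl]prop-2-enoate | CCOC(=O)/C=C/c1cc(OC)c(OCOC)c(OC)c1 | intermediate
4 | (E)-3-[3,5-dimethoxy-4-(methoxymethoxy)phenyl]prop-2-en-1-ol | OC/C=C/c1cc(OC)c(OCOC)c(OC)c1 | intermediate
5 | {(2S,3S)-3-[3,5-dimethoxy-4-(methoxymethoxy)phenyl]oxiran-2-yl}methanol | COc1cc([C@@H]2O[C@H]2CO)cc(OC)c1OCOC | intermediate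
6 | tert-butyl({(2S,3S)-3-[3,5-dimethoxy-4-(methoxymethoxy)phenyl]oxiran-2-yl}methoxy)dimethylsilane | COc1cc([C@@H]2O[C@H]2CO[Si](C)(C)C(C)(C)C)cc(OC)c1OCOC | intermediate
7 | methyl 3,4-dihydroxy-5-methoxybenzoate | COC(=O)c1cc(O)c(O)c(OC)c1 | starting material
8 | methyl 3-hydroxy-5-methoxy-4-(prop-2-en-1-yloxy)benzoate | COC(=O)c1cc(O)c(OCC=C)c(OC)c1 | intermediate
9 | methyl 3-{(1R,2S)-3-[(tert-butyldimethylsilyl)oxy]-1-[3,5-dimethoxy-4-(methoxymethoxy)phenyl]-2-hydroxypropoxy}-5-methoxy-4-(prop-2-en-1-yloxy)benzoate | COc1cc([C@@H](Oc2cc(C(=O)OC)cc(OC)c2OCC=C)[C@@H](O)CO[Si](C)(C)C(C)(C)C)cc(OC)c1OCOC | intermediate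
10 | methyl 3-{(1R,2S)-3-[(tert-butyldimethylsilyl)oxy]-1-[3,5-dimethoxy-4-(methoxymethoxy)phenyl]-2-hydroxypropoxy}-4-hydroxy-5-methoxybenzoate | COc1cc([C@@H](Oc2cc(C(=O)OC)cc(OC)c2O)[C@@H](O)CO[Si](C)(C)C(C)(C)C)cc(OC)c1OCOC | intermediate
11 | methyl (2R,3R)-2-{[(tert-butyldimethylsilyl)oxy]methyl}-3-[3,5-dimethoxy-4-(methoxymethoxy)phenyl]-8-methoxy-2,3-dihydro-1,4-benzodioxine-6-carboxylate | COc1cc([C@H]2Oc3cc(C(=O)OC)cc(OC)c3O[C@@H]2CO[Si](C)(C)C(C)(C)C)cc(OC)c1OCOC | intermediate
12 | triacetic acid lactone (4-hydroxy-6-methyl-2H-pyran-2-one) | Cc1cc(O)cc(=O)o1 | starting material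
13 | tetraacetic acid lactone (4-hydroxy-6-(2-oxopropyl)-2H-pyran-2-one) | CC(=O)Cc1cc(O)cc(=O)o1 | intermediate
14 | 4-hydroxy-6-[4-(BD)-2,4-dioxobutyl]-2H-pyran-2-one | COc1cc([C@H]2Oc3cc(C(=O)CC(=O)Cc4cc(O)cc(=O)o4)cc(OC)c3O[C@@H]2CO[Si](C)(C)C(C)(C)C)cc(OC)c1OCOC | intermediate
15 | methyl 9-(BD)-3,5,7,9-tetraoxononanoate | COc1cc([C@H]2Oc3cc(C(=O)CC(=O)CC(=O)CC(=O)CC(=O)OC)cc(OC)c3O[C@@H]2CO[Si](C)(C)C(C)(C)C)cc(OC)c1OCOC | intermediate
16 | 1-(BD)-3-(2,4,6-trihydroxyphenyl)propane-1,3-dione | COc1cc([C@H]2Oc3cc(C(=O)CC(=O)c4c(O)cc(O)cc4O)cc(OC)c3O[C@@H]2CO[Si](C)(C)C(C)(C)C)cc(OC)c1OCOC | intermediate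
17 | 1-[(2R,3R)-3-(4-hydroxy-3,5-dimethoxyphenyl)-2-(hydroxymethyl)-8-methoxy-2,3-dihydro-1,4-benzodioxin-6-yl]-3-(2,4,6-trihydroxyphenyl)propane-1,3-dione | COc1cc([C@H]2Oc3cc(C(=O)CC(=O)c4c(O)cc(O)cc4O)cc(OC)c3O[C@@H]2CO)cc(OC)c1O | intermediate
18 | palstatin, 2-[(2R,3R)-3-(4-hydroxy-3,5-dimethoxyphenyl)-2-(hydroxymethyl)-8-methoxy-2,3-dihydro-1,4-benzodioxin-6-yl]-5,7-dihydroxy-4H-chromen-4-one | COc1cc([C@H]2Oc3cc(-c4cc(=O)c5c(O)cc(O)cc5o4)cc(OC)c3O[C@@H]2CO)cc(OC)c1O | target

Total step count: 13. Longest linear sequence: 11 steps (1–5, 7–9, 11–13).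

Steps most likely to fail

Step 12 (bears the label): the opened chain may fold by aldol addition and dehydration instead of by acyl substitution at C5, or the pyranone anion may resist methanolysis. The fallback uses known chemistry, sets out from 11 and comes back at 18. Saponification of 11 (LiOH, THF–MeOH–H2O) gives the carboxylic acid F1. This is coupled (1-ethyl-3-(3-dimethylaminopropyl)carbodiimide, 4-dimethylaminopyridine, CH2Cl2) with commercial 1-[2-hydroxy-4,6-bis(methoxymethoxy)phenyl]ethanone to give the aryl ester F2. A Baker–Venkataraman rearrangement (LiN(SiMe3)2, THF, −78 °C to rt) moves the aroyl group onto the acetyl carbon and gives the o-hydroxyaryl diketone F3. The conditions of step 13 then close ring C and remove the three MOM groups and the silyl ether. Ring A is then bought rather than folded.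

Step 11: acyl transfer from the electron-rich benzoate to the sparingly soluble trianion may be slow, and proton transfer from the product may consume the nucleophile. The fallback works at a lower oxidation level, sets out from 11 and comes back at 14. Reduction (iBu2AlH, CH2Cl2, −78 °C) gives the benzylic alcohol F4, and MnO2 in CH2Cl2 gives the aldehyde F5. The trianion of 13 adds to this far better electrophile at −78 °C in an aldol addition and gives the β-hydroxy ketone F6 (both carbinol epimers, which is of no consequence). 2-Iodoxybenzoic acid in hot ethyl acetate then oxidises it to the 1,3-diketone 14.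

Step 4: the Lewis-acidic titanium alkoxide may ionise the electron-rich benzylic epoxide during the reaction or the work-up, with opening by isopropanol or tartrate and loss of material and enantiomeric purity. The fallback avoids any Lewis acid, sets out from 4 and comes back at 6. Silylation first (TBSCl, imidazole, CH2Cl2) gives the (E)-cinnamyl silyl ether F7. A Shi epoxidation then transfers oxygen from the chiral dioxirane to the trans alkene and gives 6 directly. It uses the enantiomer of the D-fructose-derived ketone (made from L-sorbose), KHSO5, K2CO3 buffer near pH 10.5, and MeCN–dimethoxymethane–water at 0 °C.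

Further compounds
F1 | step 12 | (2R,3R)-2-{[(tert-butyldimethylsilyl)oxy]methyl}-3-[3,5-dimethoxy-4-(methoxymethoxy)phenyl]-8-methoxy-2,3-dihydro-1,4-benzodioxine-6-carboxylic acid (BD-CO2H) | COc1cc([C@H]2Oc3cc(C(=O)O)cc(OC)c3O[C@@H]2CO[Si](C)(C)C(C)(C)C)cc(OC)c1OCOC
F2 | step 12 | 2-acetyl-3,5-bis(methoxymethoxy)phenyl ester of BD-CO2H | COc1cc([C@H]2Oc3cc(C(=O)Oc4cc(OCOC)cc(OCOC)c4C(C)=O)cc(OC)c3O[C@@H]2CO[Si](C)(C)C(C)(C)C)cc(OC)c1OCOC
F3 | step 12 | 1-(BD)-3-[2-hydroxy-4,6-bis(methoxymethoxy)phenyl]propane-1,3-dione | COc1cc([C@H]2Oc3cc(C(=O)CC(=O)c4c(O)cc(OCOC)cc4OCOC)cc(OC)c3O[C@@H]2CO[Si](C)(C)C(C)(C)C)cc(OC)c1OCOC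
F4 | step 11 | (BD)methanol | COc1cc([C@H]2Oc3cc(CO)cc(OC)c3O[C@@H]2CO[Si](C)(C)C(C)(C)C)cc(OC)c1OCOC
F5 | step 11 | BD-carbaldehyde | COc1cc([C@H]2Oc3cc(C=O)cc(OC)c3O[C@@H]2CO[Si](C)(C)C(C)(C)C)cc(OC)c1OCOC
F6 | step 11 | 4-hydroxy-6-[4-(BD)-4-hydroxy-2-oxobutyl]-2H-pyran-2-one (both carbinol epimers) | COc1cc([C@H]2Oc3cc(C(O)CC(=O)Cc4cc(O)cc(=O)o4)cc(OC)c3O[C@@H]2CO[Si](C)(C)C(C)(C)C)cc(OC)c1OCOC
F7 | step 4 | tert-butyl({(E)-3-[3,5-dimethoxy-4-(methoxymethoxy)phenyl]prop-2-en-1-yl}oxy)dimethylsilane | COCOc1c(OC)cc(/C=C/CO[Si](C)(C)C(C)(C)C)cc1OC
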